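**Retrosynthetic overview**

1. Target 19 ⇐ silyl ether ketone 18 (Si–O cleavage) ⇐ N-methoxy-N-methylamide 15 + aryllithium 17 (acyl–aryl bond) ⇐ ester 14.
2. Feature used: the ketone carbon on C4 of the oxolane (ring O1–C2–C3–C4–C5) is treated as the former C4 carbonyl carbon of an oxan-4-one, and the cis C2-aryl/C3-CH2O pair of the oxolane is the C2/C3 pair of that oxane.
3. 14 ⇐ diazo ketone 11 by Wolff ring contraction: C3 moves from C4 to C5 of the oxane, which makes the oxolane C3–C4 bond; the oxolane is the second ring, formed by contraction.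
4. 11 ⇐ dihydropyranone 8 (conjugate reduction with enolate trifluoroacetylation, then diazo transfer); 8 ⇐ aldehyde 6 + diene 5 by catalytic asymmetric endo hetero-Diels–Alder reaction (first ring; sets C2 and C3).
5. 5 ⇐ methoxybutenone 1 (hydroxymethylation, silylation, silyl dienol ether formation).

Key step: step 7

Assumption: the enantiomer of the chromium catalyst in step 4 is the one that sends the diene to the Si face of the aldehyde carbonyl (this gives 2S); if the sense of induction is the opposite, the mirror-image catalyst is used.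

Locants: oxane O1, C2 (aryl), C3 (CH2O), C4 (C=O), C5, C6; oxolane O1, C2 (aryl), C3 (CH2O), C4 (carbonyl substituent), C5 (CH2). "Aryl" is 3,4,5-trimethoxyphenyl.

**Route**

Step 1
Reactants: 1 (E)-4-methoxybut-3-en-2-one
Product: 3 (E)-5-hydroxy-1-methoxypent-1-en-3-one, via lithium enolate 2 (not isolated)
Conditions: LiHMDS, THF, −78 °C; monomeric HCHO (from cracked paraformaldehyde), −78 °C; AcOH quench
Reagents that add atoms: formaldehyde, C=O
Why: The methyl group is the only enolisable position, so kinetic deprotonation and aldol addition to formaldehyde (hydroxymethylation) should give the β-hydroxy ketone.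

Step 2
Reactants: 3 (E)-5-hydroxy-1-methoxypent-1-en-3-one
Product: 4 (E)-5-(tert-butyldimethylsilyloxy)-1-methoxypent-1-en-3-one
Conditions: TBSCl, imidazole, CH2Cl2, 0 °C to rt
Reagents that add atoms: tert-butyldimethylsilyl chloride, CC(C)(C)[Si](C)(C)Cl
Why: Standard silylation of a primary alcohol under mild, non-acidic conditions that leave the β-methoxy enone intact.

Step 3
Reactants: 4 (E)-5-(tert-butyldimethylsilyloxy)-1-methoxypent-1-en-3-one
Product: 5 (1E,3Z)-5-(tert-butyldimethylsilyloxy)-1-methoxy-3-(triethylsilyloxy)penta-1,3-diene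
Conditions: TESOTf, Et3N, Et2O, −78 to 0 °C
Reagents that add atoms: triethylsilyl trifluoromethanesulfonate, CC[Si](CC)(CC)OS(=O)(=O)C(F)(F)F
Why: Soft enolisation (silyl triflate/amine) at the only enolisable α-position gives the 1-methoxy-3-silyloxy diene, with the Z enol ether (OSi cis to CH2OTBS) as the usual outcome for such ketones.

Step 4
Reactants: 5 (1E,3Z)-5-(tert-butyldimethylsilyloxy)-1-methoxy-3-(triethylsilyloxy)penta-1,3-diene; 6 3,4,5-trimethoxybenzaldehyde
Product: 8 (2S,3S)-3-(tert-butyldimethylsilyloxymethyl)-2-(3,4,5-trimethoxyphenyl)-2,3-dihydro-4H-pyran-4-one, via cycloadduct 7 (not isolated)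
Conditions: chiral tridentate Schiff-base Cr(III)Cl complex [from 3-(1-adamantyl)-2-hydroxy-5-methylbenzaldehyde and cis-1-amino-2-indanol] 5 mol %, 4 Å MS, acetone, rt; then TFA (cat.), CH2Cl2, 0 °C
Reagents that add atoms: none
Why: Lewis-acid-catalysed hetero-Diels–Alder reaction joins the aldehyde carbon to the silyl enol ether terminus and the aldehyde oxygen to C1; the Z enol ether puts CH2OTBS "outside" and the aryl group sits endo (Lewis acid anti to aryl), so C2/C3 should come out cis, the catalyst fixes the face (2S,3S), and acid then expels methanol and the triethylsilyl group to give the enone.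

Step 5
Reactants: 8 (2S,3S)-3-(tert-butyldimethylsilyloxymethyl)-2-(3,4,5-trimethoxyphenyl)-2,3-dihydro-4H-pyran-4-one
Product: 10 (2S,3S)-3-(tert-butyldimethylsilyloxymethyl)-5-(trifluoroacetyl)-2-(3,4,5-trimethoxyphenyl)oxan-4-one, via lithium enolate 9 (not isolated)
Conditions: L-Selectride (1.05 equiv), THF, −78 °C; CF3CO2CH2CF3, −78 °C; cold dilute HCl work-up; used crude
Reagents that add atoms: 2,2,2-trifluoroethyl trifluoroacetate, O=C(OCC(F)(F)F)C(F)(F)F
Why: Conjugate hydride addition to the vinylogous ester gives the C4–C5 enolate regiospecifically, and Claisen-type C-acylation of this enolate activates C5 alone, so the C3–H is never removed and the cis pair is kept.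

Step 6
Reactants: 10 (2S,3S)-3-(tert-butyldimethylsilyloxymethyl)-5-(trifluoroacetyl)-2-(3,4,5-trimethoxyphenyl)oxan-4-one
Product: 11 (2S,3S)-3-(tert-butyldimethylsilyloxymethyl)-5-diazo-2-(3,4,5-trimethoxyphenyl)oxan-4-one
Conditions: MsN3, Et3N, H2O (1 equiv), MeCN, rt
Reagents that add atoms: methanesulfonyl azide, CS(=O)(=O)N=[N+]=[N-]
Why: Regitz-type detrifluoroacetylative diazo transfer: the stabilised 1,3-dicarbonyl enolate attacks the azide and the adduct fragments with loss of the trifluoroacetyl group, while triethylamine is too weak to touch C3–H.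

Step 7
Reactants: 11 (2S,3S)-3-(tert-butyldimethylsilyloxymethyl)-5-diazo-2-(3,4,5-trimethoxyphenyl)oxan-4-one
Product: 14 methyl (2S,3S,4R)-3-(tert-butyldimethylsilyloxymethyl)-2-(3,4,5-trimethoxyphenyl)oxolane-4-carboxylate, via ketene 12 (not isolated), via C4-epimeric ester mixture 13 (not isolated)
Conditions: hν (medium-pressure Hg lamp, Pyrex, λ > 300 nm), degassed MeOH, 0–20 °C; then NaOMe (cat.), MeOH, rt
Reagents that add atoms: methanol, CO
Why: Irradiation expels N2 from the s-cis-locked α-diazo ketone while C3 shifts from the carbonyl carbon C4 to C5 (Wolff rearrangement), giving ketene 12, which methanol traps as the ester. The closest known reaction type is the photochemical Wolff ring contraction of cyclic α-diazo ketones (six- to five-membered), here with a ring oxygen β to the diazo carbon. The oxolane is closed not by cyclisation but by this 1,2-alkyl shift, which makes the oxolane C3–C4 bond and leaves the old carbonyl carbon exocyclic at the ester level. C3 migrates with retention, so the C2/C3 cis pair is unchanged; the new centre C4 is first set unselectively by protonation of the ester enol and is then put under thermodynamic control by methoxide, which should place the ester trans to the C3 substituent (the all-cis isomer is strongly disfavoured). The step needs the 1,2-shift to win over 1,2-hydride shift from C6 and O–H insertion, which the ring-enforced s-cis geometry of C=O and C=N2 (concerted loss of N2) should secure; only C3 can migrate because it is the only other substituent on the carbonyl carbon. C3 carries no acidic hydrogen in the ester, so the equilibration touches C4 only.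

Step 8
Reactants: 14 methyl (2S,3S,4R)-3-(tert-butyldimethylsilyloxymethyl)-2-(3,4,5-trimethoxyphenyl)oxolane-4-carboxylate
Product: 15 (2S,3S,4R)-3-(tert-butyldimethylsilyloxymethyl)-N-methoxy-N-methyl-2-(3,4,5-trimethoxyphenyl)oxolane-4-carboxamide
Conditions: MeNH(OMe)·HCl, i-PrMgCl, THF, −20 to 0 °C
Reagents that add atoms: N,O-dimethylhydroxylamine hydrochloride, CNOC.Cl
Why: Aminolysis of the ester by the chloromagnesium amide gives the N-methoxy-N-methylamide; C4 is already in its stable trans configuration, so any enolisation returns the same isomer.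

Step 9
Reactants: 15 (2S,3S,4R)-3-(tert-butyldimethylsilyloxymethyl)-N-methoxy-N-methyl-2-(3,4,5-trimethoxyphenyl)oxolane-4-carboxamide; 16 5-bromo-1,2,3-trimethoxybenzene
Product: 18 [(2S,3S,4R)-3-(tert-butyldimethylsilyloxymethyl)-2-(3,4,5-trimethoxyphenyl)oxolan-4-yl](3,4,5-trimethoxyphenyl)methanone, via aryllithium 17 (not isolated)
Conditions: 16, n-BuLi, THF, −78 °C; then 15, −78 to −40 °C; aq. NH4Cl
Reagents that add atoms: none
Why: Bromine–lithium exchange followed by Weinreb ketone synthesis; the chelated tetrahedral adduct stops the reaction at the ketone stage.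

Step 10
Reactants: 18 [(2S,3S,4R)-3-(tert-butyldimethylsilyloxymethyl)-2-(3,4,5-trimethoxyphenyl)oxolan-4-yl](3,4,5-trimethoxyphenyl)methanone
Product: 19 [(2S,3S,4R)-3-(hydroxymethyl)-2-(3,4,5-trimethoxyphenyl)oxolan-4-yl](3,4,5-trimethoxyphenyl)methanone
Conditions: HF·pyridine, pyridine, THF, 0 °C to rt
Reagents that add atoms: none
Why: Fluoride cleaves the primary silyl ether under non-basic conditions, so the α-centre of the β-alkoxy ketone is not exposed to base; the trans hydroxy ketone cannot close to a strain-free hemiketal and should be isolated as such.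

**Compound list**

1 | (E)-4-methoxybut-3-en-2-one | CO/C=C/C(C)=O | starting material
2 | lithium (E)-4-methoxybuta-1,3-dien-2-olate | C=C(O[Li])/C=C/OC | intermediate
3 | (E)-5-hydroxy-1-methoxypent-1-en-3-one | CO/C=C/C(=O)CCO | intermediate
4 | (E)-5-(tert-butyldimethylsilyloxy)-1-methoxypent-1-en-3-one | CO/C=C/C(=O)CCO[Si](C)(C)C(C)(C)C | intermediate
5 | (1E,3Z)-5-(tert-butyldimethylsilyloxy)-1-methoxy-3-(triethylsilyloxy)penta-1,3-diene | CO/C=C/C(O[Si](CC)(CC)CC)=C/CO[Si](C)(C)C(C)(C)C | intermediate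
6 | 3,4,5-trimethoxybenzaldehyde | COc1cc(C=O)cc(OC)c1OC | starting material
7 | (2S,3S,6R)-3-(tert-butyldimethylsilyloxymethyl)-6-methoxy-4-(triethylsilyloxy)-2-(3,4,5-trimethoxyphenyl)-3,6-dihydro-2H-pyran (all-cis) | CO[C@@H]1O[C@H](c2cc(OC)c(OC)c(OC)c2)[C@H](CO[Si](C)(C)C(C)(C)C)C(O[Si](CC)(CC)CC)=C1 | intermediate
8 | (2S,3S)-3-(tert-butyldimethylsilyloxymethyl)-2-(3,4,5-trimethoxyphenyl)-2,3-dihydro-4H-pyran-4-one (2,3-cis) | O=C1C=CO[C@H](c2cc(OC)c(OC)c(OC)c2)[C@@H]1CO[Si](C)(C)C(C)(C)C | intermediate
9 | lithium (2S,3S)-3-(tert-butyldimethylsilyloxymethyl)-2-(3,4,5-trimethoxyphenyl)-3,6-dihydro-2H-pyran-4-olate | [Li]OC1=CCO[C@H](c2cc(OC)c(OC)c(OC)c2)[C@@H]1CO[Si](C)(C)C(C)(C)C | intermediate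
10 | (2S,3S)-3-(tert-butyldimethylsilyloxymethyl)-5-(trifluoroacetyl)-2-(3,4,5-trimethoxyphenyl)oxan-4-one (C5 undefined, largely enolised) | O=C1C(C(=O)C(F)(F)F)CO[C@H](c2cc(OC)c(OC)c(OC)c2)[C@@H]1CO[Si](C)(C)C(C)(C)C | intermediate
11 | (2S,3S)-3-(tert-butyldimethylsilyloxymethyl)-5-diazo-2-(3,4,5-trimethoxyphenyl)oxan-4-one (2,3-cis) | O=C1C(=[N+]=[N-])CO[C@H](c2cc(OC)c(OC)c(OC)c2)[C@@H]1CO[Si](C)(C)C(C)(C)C | intermediate
12 | (2S,3S)-3-(tert-butyldimethylsilyloxymethyl)-4-(oxomethylidene)-2-(3,4,5-trimethoxyphenyl)oxolane (ketene) | O=C=C1CO[C@H](c2cc(OC)c(OC)c(OC)c2)[C@@H]1CO[Si](C)(C)C(C)(C)C | intermediate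
13 | methyl (2S,3S)-3-(tert-butyldimethylsilyloxymethyl)-2-(3,4,5-trimethoxyphenyl)oxolane-4-carboxylate, mixture of C4 epimers | COC(=O)C1CO[C@H](c2cc(OC)c(OC)c(OC)c2)[C@@H]1CO[Si](C)(C)C(C)(C)C | intermediate
14 | methyl (2S,3S,4R)-3-(tert-butyldimethylsilyloxymethyl)-2-(3,4,5-trimethoxyphenyl)oxolane-4-carboxylate (2,3-cis-3,4-trans) | COC(=O)[C@H]1CO[C@H](c2cc(OC)c(OC)c(OC)c2)[C@@H]1CO[Si](C)(C)C(C)(C)C | intermediate
15 | (2S,3S,4R)-3-(tert-butyldimethylsilyloxymethyl)-N-methoxy-N-methyl-2-(3,4,5-trimethoxyphenyl)oxolane-4-carboxamide | CON(C)C(=O)[C@H]1CO[C@H](c2cc(OC)c(OC)c(OC)c2)[C@@H]1CO[Si](C)(C)C(C)(C)C | intermediate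
16 | 5-bromo-1,2,3-trimethoxybenzene | COc1cc(Br)cc(OC)c1OC | starting material
17 | (3,4,5-trimethoxyphenyl)lithium | [Li]c1cc(OC)c(OC)c(OC)c1 | intermediate
18 | [(2S,3S,4R)-3-(tert-butyldimethylsilyloxymethyl)-2-(3,4,5-trimethoxyphenyl)oxolan-4-yl](3,4,5-trimethoxyphenyl)methanone | COc1cc(C(=O)[C@H]2CO[C@H](c3cc(OC)c(OC)c(OC)c3)[C@@H]2CO[Si](C)(C)C(C)(C)C)cc(OC)c1OC | intermediate
19 | [(2S,3S,4R)-3-(hydroxymethyl)-2-(3,4,5-trimethoxyphenyl)oxolan-4-yl](3,4,5-trimethoxyphenyl)methanone | COc1cc(C(=O)[C@H]2CO[C@H](c3cc(OC)c(OC)c(OC)c3)[C@@H]2CO)cc(OC)c1OC | target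

**Step count**

Total steps: 10. Longest linear sequence: 10 steps (1 to 19); bromide 16 enters in step 9 without separate steps.

**Steps most likely to fail, with fallbacks**

Step 7. The photoexcited diazo ketone (or a free acyl carbene) may be diverted into 1,2-hydride shift from C6, which returns enone 8, or into O–H insertion with methanol, instead of the shift of C3. The fallback gives up the contraction: it cuts C6 out of the six-membered ring and adds the aroyl carbon afterwards. It sets out from 8 and comes back at 18.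
- Luche reduction (NaBH4, CeCl3, MeOH, −78 °C) should give the allylic alcohol 2,3-cis-3-(tert-butyldimethylsilyloxymethyl)-2-(3,4,5-trimethoxyphenyl)-3,4-dihydro-2H-pyran-4-ol F1.
- Ozonolysis of its enol ether double bond (O3, CH2Cl2/MeOH, −78 °C; Me2S) and methanolysis of the resulting formate (K2CO3, MeOH) should let the C2 hydroxyl close onto the C5 aldehyde, giving the lactol 2,3-cis-3-(tert-butyldimethylsilyloxymethyl)-2-(3,4,5-trimethoxyphenyl)oxolane-4,5-diol F2.
- Ionic reduction of the lactol (Et3SiH, BF3·OEt2, CH2Cl2, −78 °C) should give 2,3-cis-3-(tert-butyldimethylsilyloxymethyl)-2-(3,4,5-trimethoxyphenyl)oxolan-4-ol F3.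
- Appel-type iodination (I2, PPh3, imidazole, toluene, 80 °C) should give 2,3-cis-3-(tert-butyldimethylsilyloxymethyl)-4-iodo-2-(3,4,5-trimethoxyphenyl)oxolane F4.
- Nickel-catalysed reductive acylation of F4 with 3,4,5-trimethoxybenzoyl chloride (NiCl2·glyme, 4,4'-di-tert-butyl-2,2'-bipyridine, Mn, DMA), followed by DBU equilibration at C4, should give 18. The C4 configuration of F1–F4 is irrelevant because C4 is finally set under thermodynamic control.

Step 4. The electron-rich aldehyde may react slowly, so the diene hydrolyses, and a stepwise aldol-type pathway may erode endo and facial selectivity. The fallback replaces the cycloaddition by an aldol addition and cyclisation. It sets out from ketone 4 (with aldehyde 6) and comes back at 8.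
- The (Z)-enol borinate of 4 [(–)- or (+)-diisopinocampheylboron triflate, i-Pr2NEt, CH2Cl2, −78 °C] should add to 6 to give the syn aldol (1E,4S,5S)-4-(tert-butyldimethylsilyloxymethyl)-5-hydroxy-1-methoxy-5-(3,4,5-trimethoxyphenyl)pent-1-en-3-one F5.
- Acid (TFA cat., CH2Cl2, 0 °C) should close F5 by conjugate addition of the hydroxyl and loss of methanol to the cis-dihydropyranone 8.

Step 5. The enolate from the conjugate reduction, which is associated with the trialkylborane, may be acylated incompletely or at oxygen, and proton transfer from the acidic 1,3-diketone to unreacted enolate may blur regiochemistry or epimerise C3. The fallback separates reduction from enolate formation. It sets out from 8 and comes back at 10.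
- Catalytic hydrogenation of the enol ether double bond (H2, Pd/C, EtOAc, short contact) should give the saturated ketone (2S,3S)-3-(tert-butyldimethylsilyloxymethyl)-2-(3,4,5-trimethoxyphenyl)oxan-4-one F6.
- Kinetic deprotonation of F6 on the CH2 side (LiHMDS, THF, −78 °C) regenerates enolate 9 free of boron, and trifluoroethyl trifluoroacetate then gives 10.

**Further compounds**

F1 | step 7 | 2,3-cis-3-(tert-butyldimethylsilyloxymethyl)-2-(3,4,5-trimethoxyphenyl)-3,4-dihydro-2H-pyran-4-ol (C2, C3 as in 8; C4 undefined) | OC1C=CO[C@H](c2cc(OC)c(OC)c(OC)c2)[C@@H]1CO[Si](C)(C)C(C)(C)C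
F2 | step 7 | 2,3-cis-3-(tert-butyldimethylsilyloxymethyl)-2-(3,4,5-trimethoxyphenyl)oxolane-4,5-diol (lactol; C4, C5 undefined) | OC1C(O)O[C@H](c2cc(OC)c(OC)c(OC)c2)[C@@H]1CO[Si](C)(C)C(C)(C)C
F3 | step 7 | 2,3-cis-3-(tert-butyldimethylsilyloxymethyl)-2-(3,4,5-trimethoxyphenyl)oxolan-4-ol (C4 undefined) | OC1CO[C@H](c2cc(OC)c(OC)c(OC)c2)[C@@H]1CO[Si](C)(C)C(C)(C)C
F4 | step 7 | 2,3-cis-3-(tert-butyldimethylsilyloxymethyl)-4-iodo-2-(3,4,5-trimethoxyphenyl)oxolane (C4 undefined) | IC1CO[C@H](c2cc(OC)c(OC)c(OC)c2)[C@@H]1CO[Si](C)(C)C(C)(C)C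
F5 | step 4 | (1E,4S,5S)-4-(tert-butyldimethylsilyloxymethyl)-5-hydroxy-1-methoxy-5-(3,4,5-trimethoxyphenyl)pent-1-en-3-one | CO/C=C/C(=O)[C@@H](CO[Si](C)(C)C(C)(C)C)[C@H](O)c1cc(OC)c(OC)c(OC)c1
F6 | step 5 | (2S,3S)-3-(tert-butyldimethylsilyloxymethyl)-2-(3,4,5-trimethoxyphenyl)oxan-4-one | O=C1CCO[C@H](c2cc(OC)c(OC)c(OC)c2)[C@@H]1CO[Si](C)(C)C(C)(C)C
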